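## Retrosynthetic overview

1. Target 18 ⇐ desilylation of 17 ⇐ acylation of 6β‑alcohol 16 ⇐ α‑face hydride reduction at C6 and α‑face enolate hydroxylation at C7 of the 8(9)‑en‑6‑one 12; both oxygen stereocentres are relayed from the trans ring fusion.
2. 12 ⇐ C9–C11 B‑alkyl Suzuki–Miyaura coupling of enol triflate 7 with the C11–C16 alkylborane 11; 7 ⇐ conjugate reduction/enolate triflation (fixes C8=C9) and ring A hydrogenation of trans ene‑dione 4 ⇐ C5 epimerization of adduct 3.
3. 3 ⇐ catalytic enantioselective Diels–Alder reaction forming C1–C10 and C4–C5 at once: 2,6‑dimethyl‑1,4‑benzoquinone 1 (ring B, dienophile C5=C10) + 4‑methylpenta‑1,3‑diene 2 (C1–C4 with both C4 methyls).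
4. Enabling feature: the oxygenated C6 and the side‑chain carbon C9 stand para across ring B and flank the ring‑fusion bond C5–C10, and C8 and C10 each carry a methyl, so ring B is a latent 2,6‑dimethyl‑p‑benzoquinone whose C5=C10 bond is a dienophile; ring A adds only the unfunctionalized arc C1–C2–C3–C4 ending in the gem‑dimethyl carbon, which is a 1,3‑diene.
5. Ring order: ring B is bought as the quinone, ring A is closed in step 1, the side chain is joined in step 7.

Key step: step 1

Remark (numbering): labdane numbering is used (ring A = C1–C5, C10; ring B = C5–C10; side chain C11–C16); the target is the 6‑isovalerate of labda‑8,13E‑diene‑6β,7α,15‑triol with 5α‑H and 10β‑CH3 (5S,6S,7S,10S).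

Remark (assumption): the (R)‑catalyst in step 1 is assigned from the accepted pre‑transition‑state model of cationic oxazaborolidines; this is a prediction, and the (S)‑catalyst is the mirror‑image option.

## Route

Step 1
Reactants: 1 2,6‑dimethyl‑1,4‑benzoquinone; 2 4‑methylpenta‑1,3‑diene
Product: 3 cis‑fused adduct (4aR,8aS)‑2,5,5,8a‑tetramethyl‑4a,5,8,8a‑tetrahydronaphthalene‑1,4‑dione
Conditions: (R)‑1‑(2‑methylphenyl)‑3,3‑diphenyl‑tetrahydropyrrolo[1,2‑c][1,3,2]oxazaborole (20 mol%) protonated with Tf2NH (20 mol%), 2 (3 equiv, slow addition), CH2Cl2, −78 → −20 °C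
Reagents that add atoms: none
Why: Enantioselective Diels–Alder reaction of a quinone under chiral cationic oxazaborolidine catalysis, the closest known reaction type being the catalytic asymmetric and the Lewis‑acid‑promoted [4+2] cycloadditions of 2,6‑dimethyl‑1,4‑benzoquinone with acyclic dienes; the mechanism is a concerted, asynchronous [4+2] in which the CH2 terminus of the diene (C1, the more nucleophilic terminus because of the donor methyls at C4) bonds first to the methyl‑bearing quinone carbon (C10) and the CMe2 terminus (C4) then closes onto the CH carbon (C5). Ring A is closed by this one intermolecular suprafacial [4+2] event, both bonds forming on the same face of the C5=C10 dienophile. C10 (quaternary) is set in the absolute sense by the catalyst, which binds the more basic and less hindered C6 carbonyl and screens one quinone face; C5 follows as cis to the C10 methyl by suprafacial addition and is corrected in step 2. The step needs regioselectivity (catalyst coordination at the C6 carbonyl makes C10 the β‑carbon, and sterics agree because the CMe2 terminus meets the unsubstituted carbon), site selectivity (the two quinone C=C bonds are symmetry‑equivalent and the remaining C7=C8 ene‑dione bond of the adduct is deactivated) and face selectivity (catalyst); endo/exo selectivity is irrelevant because neither diene terminus is stereogenic. The low s‑cis population of the diene is the kinetic handicap and is answered by the strongly activating cationic catalyst and the excess of diene.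

Step 2
Reactants: 3 cis‑fused adduct
Product: 4 trans‑fused ene‑dione (4aS,8aS)‑2,5,5,8a‑tetramethyl‑4a,5,8,8a‑tetrahydronaphthalene‑1,4‑dione
Conditions: DBU (0.2 equiv), toluene, 25 °C, under argon
Reagents that add atoms: none
Why: Base‑mediated epimerization through the C5=C6 dienolate, in which C5 (the only enolizable ring‑fusion centre, α to the C6 ketone) should equilibrate to the trans‑decalin typical of 4,4,10‑trimethyl‑6‑oxodecalins, reprotonation from the α‑face opposite the C10 and C4β methyls being also the kinetically preferred course, while quaternary C10 cannot change.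

Step 3
Reactants: 4 trans‑fused ene‑dione
Product: 6 enol triflate (4aS,8aS)‑2,5,5,8a‑tetramethyl‑4‑oxo‑3,4,4a,5,8,8a‑hexahydronaphthalen‑1‑yl trifluoromethanesulfonate, via lithium enolate 5 (not isolated)
Conditions: LiBH(s‑Bu)3 (1.05 equiv), THF, −78 °C; then N‑(5‑chloropyridin‑2‑yl)‑bis(trifluoromethanesulfonyl)imide, −78 → 0 °C
Reagents that add atoms: N‑(5‑chloropyridin‑2‑yl)‑bis(trifluoromethanesulfonyl)imide, FC(F)(F)S(=O)(=O)N(c1ccc(Cl)cn1)S(=O)(=O)C(F)(F)F
Why: Conjugate reduction of the ene‑dione by a hindered trialkylborohydride at the unsubstituted β‑carbon C7 gives regiospecifically the tetrasubstituted C8=C9 enolate, whose in situ O‑triflation (enolate triflation) turns the C9 oxygen into a cross‑coupling handle and fixes C8=C9 in its final place without forming a stereocentre.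

Step 4
Reactants: 6 enol triflate
Product: 7 ring A saturated enol triflate (4aS,8aS)‑2,5,5,8a‑tetramethyl‑4‑oxo‑3,4,4a,5,6,7,8,8a‑octahydronaphthalen‑1‑yl trifluoromethanesulfonate
Conditions: H2 (3 atm), RhCl(PPh3)3 (5 mol%), toluene, 25 °C
Reagents that add atoms: none
Why: Homogeneous hydrogenation with RhCl(PPh3)3 should reduce only the cis‑disubstituted ring A alkene, the tetrasubstituted enol triflate and the hindered ketone being inert to this catalyst, and no stereocentre is formed.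

Step 5
Reactants: 8 (E)‑3‑methylpent‑2‑en‑4‑yn‑1‑ol
Product: 9 (E)‑tert‑butyl‑dimethyl‑[(3‑methylpent‑2‑en‑4‑ynyl)oxy]silane
Conditions: TBSCl, imidazole, CH2Cl2, 0 → 25 °C
Reagents that add atoms: tert‑butyldimethylsilyl chloride, CC(C)(C)[Si](C)(C)Cl
Why: Standard silyl ether protection of a primary allylic alcohol, which carries the E‑configured C13=C14 unit of the target unchanged.

Step 6
Reactants: 9 silyl enyne
Product: 10 (E)‑tert‑butyl‑dimethyl‑[(3‑methylpenta‑2,4‑dienyl)oxy]silane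
Conditions: H2 (1 atm), Pd/CaCO3 poisoned with Pb(OAc)2, quinoline, hexane, 25 °C
Reagents that add atoms: none
Why: Semi‑hydrogenation of the terminal alkyne over poisoned palladium stops at the vinyl group and leaves the E‑trisubstituted alkene untouched.

Step 7
Reactants: 7 ring A saturated enol triflate; 10 silyl diene
Product: 12 (4aS,8aS)‑4‑[(E)‑5‑[tert‑butyl(dimethyl)silyl]oxy‑3‑methylpent‑3‑enyl]‑3,4a,8,8‑tetramethyl‑4a,5,6,7,8,8a‑hexahydro‑2H‑naphthalen‑1‑one, via alkylborane 11 (not isolated)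
Conditions: 10, 9‑BBN‑H, THF, 0 → 25 °C; then 7, PdCl2(dppf) (10 mol%), AsPh3, aqueous K3PO4, DMF, 25 → 45 °C
Reagents that add atoms: none
Why: B‑alkyl Suzuki–Miyaura coupling, in which 9‑BBN hydroborates only the terminal vinyl group of the diene (anti‑Markovnikov) and the primary alkylborane couples with the enol triflate as known for 2,6,6‑trisubstituted cyclohexenyl triflates, forming C9–C11 with retention of the C8=C9 position and the E geometry of C13=C14.

Step 8
Reactants: 12 β,γ‑unsaturated ketone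
Product: 15 (2S,4aS,8aS)‑4‑[(E)‑5‑[tert‑butyl(dimethyl)silyl]oxy‑3‑methylpent‑3‑enyl]‑3,4a,8,8‑tetramethyl‑2‑triethylsilyloxy‑4a,5,6,7,8,8a‑hexahydro‑2H‑naphthalen‑1‑one, via potassium dienolate 13 (not isolated), via potassium alkoxide 14 (not isolated)
Conditions: KN(SiMe3)2, THF, −78 °C; 2‑(phenylsulfonyl)‑3‑phenyloxaziridine, −78 °C; then Et3SiCl, −78 → 0 °C
Reagents that add atoms: 2‑(phenylsulfonyl)‑3‑phenyloxaziridine, O=S(=O)(N1OC1c1ccccc1)c1ccccc1; chlorotriethylsilane, CC[Si](CC)(CC)Cl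
Why: Deprotonation at the doubly activated C7 (α to the ketone and allylic) gives the extended dienolate, which is hydroxylated at its α‑carbon by the N‑sulfonyloxaziridine (enolate oxidation) from the α‑face, opposite the β‑oriented C10 and C4 methyls and along the axial trajectory, setting 7α‑O (7S), and silylation of the alkoxide in the same flask forestalls α‑ketol isomerization.

Step 9
Reactants: 15 α‑silyloxy ketone
Product: 16 (1S,2S,4aS,8aS)‑4‑[(E)‑5‑[tert‑butyl(dimethyl)silyl]oxy‑3‑methylpent‑3‑enyl]‑3,4a,8,8‑tetramethyl‑2‑triethylsilyloxy‑1,2,4a,5,6,7,8,8a‑octahydronaphthalen‑1‑ol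
Conditions: LiAlH4, Et2O, −78 → 0 °C
Reagents that add atoms: none
Why: Hydride reduction of the hindered C6 ketone should occur from the α‑face because the β‑face is blocked by the 1,3‑syn‑axial C10 and C4β methyls (the usual behaviour of 6‑ketones in 4,4,10‑trimethyl‑trans‑decalins and of 7α‑substituted 6‑oxo steroids), giving the axial 6β‑alcohol (6S) trans‑diaxial to the 7α‑silyloxy group.

Step 10
Reactants: 16 6β‑alcohol
Product: 17 [(1S,2S,4aS,8aS)‑4‑[(E)‑5‑[tert‑butyl(dimethyl)silyl]oxy‑3‑methylpent‑3‑enyl]‑3,4a,8,8‑tetramethyl‑2‑triethylsilyloxy‑1,2,4a,5,6,7,8,8a‑octahydronaphthalen‑1‑yl] 3‑methylbutanoate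
Conditions: 3‑methylbutanoyl chloride (excess), DMAP, pyridine, CH2Cl2, 25 → 40 °C
Reagents that add atoms: 3‑methylbutanoyl chloride, CC(C)CC(=O)Cl
Why: DMAP‑catalysed acylation of the only free hydroxyl, in which the trans‑diaxial disposition of O6 and O7 precludes silyl or acyl migration.

Step 11
Reactants: 17 bis‑silyl ether ester
Product: 18 target, [(1S,2S,4aS,8aS)‑2‑hydroxy‑4‑[(E)‑5‑hydroxy‑3‑methylpent‑3‑enyl]‑3,4a,8,8‑tetramethyl‑1,2,4a,5,6,7,8,8a‑octahydronaphthalen‑1‑yl] 3‑methylbutanoate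
Conditions: HF·pyridine, pyridine, THF, 0 → 25 °C
Reagents that add atoms: none
Why: Fluoride‑mediated cleavage of both silyl ethers under buffered, weakly acidic conditions should leave the ester and both allylic alcohols intact and cannot trigger acyl migration across the trans‑diaxial diol.

## Compound list

1 | 2,6‑dimethyl‑1,4‑benzoquinone | CC1=CC(=O)C=C(C)C1=O | starting material
2 | 4‑methylpenta‑1,3‑diene | C=CC=C(C)C | starting material
3 | (4aR,8aS)‑2,5,5,8a‑tetramethyl‑4a,5,8,8a‑tetrahydronaphthalene‑1,4‑dione (cis‑fused) | O=C1C(C)=CC(=O)[C@@H]2C(C)(C)C=CC[C@]12C | intermediate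
4 | (4aS,8aS)‑2,5,5,8a‑tetramethyl‑4a,5,8,8a‑tetrahydronaphthalene‑1,4‑dione (trans‑fused) | O=C1C(C)=CC(=O)[C@H]2C(C)(C)C=CC[C@]12C | intermediate
5 | lithium (4aS,8aS)‑2,5,5,8a‑tetramethyl‑4‑oxo‑3,4,4a,5,8,8a‑hexahydronaphthalen‑1‑olate | [Li+].CC1=C([O-])[C@@]2(C)CC=CC(C)(C)[C@@H]2C(=O)C1 | intermediate
6 | (4aS,8aS)‑2,5,5,8a‑tetramethyl‑4‑oxo‑3,4,4a,5,8,8a‑hexahydronaphthalen‑1‑yl trifluoromethanesulfonate | CC1=C(OS(=O)(=O)C(F)(F)F)[C@@]2(C)CC=CC(C)(C)[C@@H]2C(=O)C1 | intermediate
7 | (4aS,8aS)‑2,5,5,8a‑tetramethyl‑4‑oxo‑3,4,4a,5,6,7,8,8a‑octahydronaphthalen‑1‑yl trifluoromethanesulfonate | CC1=C(OS(=O)(=O)C(F)(F)F)[C@@]2(C)CCCC(C)(C)[C@@H]2C(=O)C1 | intermediate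
8 | (E)‑3‑methylpent‑2‑en‑4‑yn‑1‑ol | C#C/C(C)=C/CO | starting material
9 | (E)‑tert‑butyl‑dimethyl‑[(3‑methylpent‑2‑en‑4‑ynyl)oxy]silane | C#C/C(C)=C/CO[Si](C)(C)C(C)(C)C | intermediate
10 | (E)‑tert‑butyl‑dimethyl‑[(3‑methylpenta‑2,4‑dienyl)oxy]silane | C=C/C(C)=C/CO[Si](C)(C)C(C)(C)C | intermediate
11 | 9‑[(E)‑5‑[tert‑butyl(dimethyl)silyl]oxy‑3‑methylpent‑3‑enyl]‑9‑borabicyclo[3.3.1]nonane | CC(C)(C)[Si](C)(C)OC/C=C(\C)CCB1C2CCCC1CCC2 | intermediate
12 | (4aS,8aS)‑4‑[(E)‑5‑[tert‑butyl(dimethyl)silyl]oxy‑3‑methylpent‑3‑enyl]‑3,4a,8,8‑tetramethyl‑4a,5,6,7,8,8a‑hexahydro‑2H‑naphthalen‑1‑one | CC1=C(CC/C(C)=C/CO[Si](C)(C)C(C)(C)C)[C@@]2(C)CCCC(C)(C)[C@@H]2C(=O)C1 | intermediate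
13 | potassium dienolate of 12 (C6 enolate, C6=C7–C8=C9) | [K+].CC1=C(CC/C(C)=C/CO[Si](C)(C)C(C)(C)C)[C@@]2(C)CCCC(C)(C)[C@@H]2C([O-])=C1 | intermediate
14 | potassium (2S,4aS,8aS)‑alkoxide of the 7α‑hydroxy‑6‑ketone | [K+].CC1=C(CC/C(C)=C/CO[Si](C)(C)C(C)(C)C)[C@@]2(C)CCCC(C)(C)[C@@H]2C(=O)[C@H]1[O-] | intermediate
15 | (2S,4aS,8aS)‑4‑[(E)‑5‑[tert‑butyl(dimethyl)silyl]oxy‑3‑methylpent‑3‑enyl]‑3,4a,8,8‑tetramethyl‑2‑triethylsilyloxy‑4a,5,6,7,8,8a‑hexahydro‑2H‑naphthalen‑1‑one | CC1=C(CC/C(C)=C/CO[Si](C)(C)C(C)(C)C)[C@@]2(C)CCCC(C)(C)[C@@H]2C(=O)[C@H]1O[Si](CC)(CC)CC | intermediate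
16 | (1S,2S,4aS,8aS)‑4‑[(E)‑5‑[tert‑butyl(dimethyl)silyl]oxy‑3‑methylpent‑3‑enyl]‑3,4a,8,8‑tetramethyl‑2‑triethylsilyloxy‑1,2,4a,5,6,7,8,8a‑octahydronaphthalen‑1‑ol | CC1=C(CC/C(C)=C/CO[Si](C)(C)C(C)(C)C)[C@@]2(C)CCCC(C)(C)[C@@H]2[C@H](O)[C@H]1O[Si](CC)(CC)CC | intermediate
17 | 3‑methylbutanoate of 16 | CC1=C(CC/C(C)=C/CO[Si](C)(C)C(C)(C)C)[C@@]2(C)CCCC(C)(C)[C@@H]2[C@H](OC(=O)CC(C)C)[C@H]1O[Si](CC)(CC)CC | intermediate
18 | [(1S,2S,4aS,8aS)‑2‑hydroxy‑4‑[(E)‑5‑hydroxy‑3‑methylpent‑3‑enyl]‑3,4a,8,8‑tetramethyl‑1,2,4a,5,6,7,8,8a‑octahydronaphthalen‑1‑yl] 3‑methylbutanoate | CC1=C(CC/C(C)=C/CO)[C@@]2(C)CCCC(C)(C)[C@@H]2[C@H](OC(=O)CC(C)C)[C@H]1O | target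

## Step count and risks

Total step count: 11. Longest linear sequence: 9 steps (1, 2, 3, 4, 7, 8, 9, 10, 11).

Steps most likely to fail:

1. Step 1. The diene populates its s‑cis conformer poorly, so the cycloaddition may be outrun by acid‑induced oligomerization of the diene, or may need temperatures at which regio‑ and enantiocontrol erode. Fallback: setting out from 1, the far more reactive 2‑silyloxy diene tert‑butyl‑dimethyl‑[(4‑methylpenta‑1,3‑dien‑2‑yl)oxy]silane F1 (from mesityl oxide with LDA and TBSCl, THF, −78 °C) would be used under the same cationic oxazaborolidine catalysis. Its enol ether CH2 terminus should bond to C10 for the same electronic reason, giving the silyl enol ether adduct (4aR,8aS)‑7‑silyloxy ene‑dione F2. The surplus oxygen at C2 would then be excised: fluoride‑triggered exchange to the C2 enol triflate F3 (Bu4N Ph3SiF2, N‑(5‑chloropyridin‑2‑yl)‑bis(trifluoromethanesulfonyl)imide, THF, 0 °C), then palladium‑catalysed formate reduction of the C–OTf bond (Pd(OAc)2, PPh3, HCO2H, Bu3N, DMF, 60 °C). This should leave the C2=C3 alkene, which is compound 3, where the route is rejoined.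

2. Step 7. Oxidative addition and transmetalation at the C9 triflate, flanked by quaternary C10 and the C8 methyl, may be too slow, and the aqueous base may move the β,γ‑double bond into conjugation with the C6 ketone. Fallback: the C9–C11 bond would be made by carbonyl addition instead of cross‑coupling, setting out from 4 and from 10. Ene‑dione 4 would be hydrogenated in ring A (H2, RhCl(PPh3)3, toluene) to the saturated trans ene‑dione F4. Diene 10 would be hydroborated as in step 7 and borane 11 iodinated (I2, NaOMe, THF) to (E)‑tert‑butyl‑[(5‑iodo‑3‑methylpent‑2‑enyl)oxy]‑dimethylsilane F5. Iodine–lithium exchange (t‑BuLi, Et2O, −78 °C) would give the alkyllithium F6, transmetalated with CeCl3 to the organocerium reagent F7. F7 should add 1,2 to the C9 carbonyl of F4 from the α‑face, because the C6 carbonyl is deactivated by the β‑methyl at C8 and screened by the C4 gem‑dimethyl group, to give the γ‑hydroxy enone F8. Reduction with SmI2 (THF/MeOH, −78 °C) should expel the γ‑hydroxyl, and α‑protonation of the resulting dienolate at C7 returns the β,γ‑unsaturated ketone 12.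

3. Step 2. The equilibrium may not favour the trans‑fused isomer enough, or prolonged base contact may degrade the ene‑dione. Fallback: thermodynamic control would be replaced by irreversible kinetic protonation. Setting out from 3, soft enolization (TBSOTf, Et3N, CH2Cl2, 0 °C) would give the silyl dienol ether (8aS)‑4‑silyloxy dienone F9, in which C5 is trigonal. Protodesilylation at low temperature (HF·pyridine, THF, −78 °C) should deliver the proton to C5 from the α‑face, opposite the C10 and C4β methyl groups, and return the trans‑fused ene‑dione 4.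

Further compounds
F1 | step 1 | tert‑butyl‑dimethyl‑[(4‑methylpenta‑1,3‑dien‑2‑yl)oxy]silane | C=C(O[Si](C)(C)C(C)(C)C)C=C(C)C
F2 | step 1 | (4aR,8aS)‑7‑[tert‑butyl(dimethyl)silyl]oxy‑2,5,5,8a‑tetramethyl‑4a,5,8,8a‑tetrahydronaphthalene‑1,4‑dione | O=C1C(C)=CC(=O)[C@@H]2C(C)(C)C=C(O[Si](C)(C)C(C)(C)C)C[C@]12C
F3 | step 1 | (4aR,8aS)‑2,5,5,8a‑tetramethyl‑1,4‑dioxo‑1,4,4a,5,8,8a‑hexahydronaphthalen‑7‑yl trifluoromethanesulfonate (ring numbering of F2) | O=C1C(C)=CC(=O)[C@@H]2C(C)(C)C=C(OS(=O)(=O)C(F)(F)F)C[C@]12C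
F4 | step 7 | (4aS,8aS)‑2,5,5,8a‑tetramethyl‑4a,5,6,7,8,8a‑hexahydronaphthalene‑1,4‑dione | O=C1C(C)=CC(=O)[C@H]2C(C)(C)CCC[C@]12C
F5 | step 7 | (E)‑tert‑butyl‑[(5‑iodo‑3‑methylpent‑2‑enyl)oxy]‑dimethylsilane | ICC/C(C)=C/CO[Si](C)(C)C(C)(C)C
F6 | step 7 | [(E)‑5‑[tert‑butyl(dimethyl)silyl]oxy‑3‑methylpent‑3‑enyl]lithium | [Li]CC/C(C)=C/CO[Si](C)(C)C(C)(C)C
F7 | step 7 | dichloro‑[(E)‑5‑[tert‑butyl(dimethyl)silyl]oxy‑3‑methylpent‑3‑enyl]cerium | Cl[Ce](Cl)CC/C(C)=C/CO[Si](C)(C)C(C)(C)C
F8 | step 7 | (4S,4aS,8aS)‑4‑hydroxy‑4‑[(E)‑5‑[tert‑butyl(dimethyl)silyl]oxy‑3‑methylpent‑3‑enyl]‑3,4a,8,8‑tetramethyl‑4a,5,6,7,8,8a‑hexahydronaphthalen‑1(4H)‑one | O[C@@]1(CC/C(C)=C/CO[Si](C)(C)C(C)(C)C)C(C)=CC(=O)[C@H]2C(C)(C)CCC[C@]12C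
F9 | step 2 | (8aS)‑4‑[tert‑butyl(dimethyl)silyl]oxy‑2,5,5,8a‑tetramethyl‑5,8‑dihydronaphthalen‑1(8aH)‑one | O=C1C(C)=CC(O[Si](C)(C)C(C)(C)C)=C2C(C)(C)C=CC[C@]12C
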